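Measure the solid before anything else, and measure it in two flasks.

| flask | solid substrate | reagent | remark | time |
|---|---|---|---|---|
| Monday's | 0.0083 M | 0.18 M | run made earlier |  |
| Friday's | 0.11 M | 0.18 M | run made earlier |  |
| north-east | 0.0060 M | 0.180 M |  | 1.5 h |
| east | 0.012 M | 0.180 M |  | 1.5 h |
| north | 0.025 M | 0.180 M |  | 1.5 h |
| north-west | 0.050 M | 0.180 M |  | 1.5 h |
| south | 0.10 M | 0.180 M |  | 1.5 h |

| run | time / min | target / % | solid substrate / % |
|---|---|---|---|
| Monday's | 6.00 | 0.7 | 91.9 |
| Monday's | 15.0 | 4.0 | 79.5 |
| Monday's | 30.0 | 11.8 | 59.1 |
| Monday's | 50.0 | 29.4 | 32.2 |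
| Monday's | 60.0 | 39.4 | 19.7 |
| Friday's | 12.0 | 0.1 | 98.7 |
| Friday's | 25.0 | 0.9 | 97.2 |
| Friday's | 40.0 | 1.0 | 95.9 |
| Friday's | 50.0 | 1.8 | 94.3 |
| Friday's | 60.0 | 1.5 | 92.7 |

(each reading ± 0.3 percentage points)

- the numbers in the tables scatter with a standard deviation of 0.3 percentage points
- at the start none of the solid substrate is in solution
- a reading or a percentage of target counts all its forms, free or not
- the concentration of target that is asked is that of its free form alone
- "hardly changes" means that all values lie within two and a half points (for a concentration: within two and a half percent of the largest)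

1. [target] (only what is free in solution) at the end for north-east, east, north, north-west, south, in this order
2. the shape of the row from first to last (rises all the way / falls all the way / rises, then falls / falls, then rises / hardly changes)

Start with Monday's run. Solid substrate falls from 91.9 % to 19.7 % of its charge between 6.00 min and 60.0 min, which reads as 0.111 mM min⁻¹. Call this the feed: the concentration of solid substrate leaving the solid per minute, a zero-order supply as long as solid remains.

Friday's run is the second way, with a charge 13.3 times Monday's. Up to 25.0 min it gives 0.123 mM min⁻¹, as near as a scatter of 0.3 percentage points allows on so large a charge. So the load hardly matters there.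

After that the two part: from 25.0 min to 60.0 min Friday's solid goes at 0.141 mM min⁻¹, faster than Monday's feed. Yet at 60.0 min Friday's scattered reading of target stands for 1.65 mM, less than the 3.27 mM read on Monday, although Friday's charge is the larger. Read late Friday as the one that cheats: more solid lost and less target suggest that solid and target are consuming each other. Keep Monday's number.

Now set the zero of the scale. A feed independent of load puts the same 9.99 mM through the solid in 1.5 h, so the plain case is a flat row. East should then keep 16.8 % of its solid. North-east is the exception, because its charge lasts 54.1 min, less than the time allowed, so its ceiling is its charge of 0.0060 M. Losses that grow with load then bend the flat part downward, so I expect a rise and then a fall, but I commit to a ceiling, not to a row.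

The forecast gives 0.0048 M, 0.0061 M, 0.0054 M, 0.0043 M and 0.003 M, shape "rises, then falls", arguing that “High loads lose more target”.

The flask gives 0.00318 M, 0.00396 M, 0.00369 M, 0.00323 M and 0.00253 M, shape "rises, then falls".

    solid substrate ⇌ dissolved substrate, rate k1*(cs1 - [dissolved substrate]) while solid is left; crystals form when [dissolved substrate] > cs1 (solubility = 30.0 mM, k = 6.60 × 10⁻⁵ s⁻¹)
    dissolved substrate + reagent → target (k = 0.00240 M⁻¹ s⁻¹)
    2 dissolved substrate → side product A (k = 3.30 × 10⁻⁴ M⁻¹ s⁻¹)
    solid product ⇌ target, rate k4*(cs4 - [target]) while solid is left; crystals form when [target] > cs4 (solubility = 42.0 mM, k = 0.00260 s⁻¹)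
    solid substrate + target → side product B (k = 0.00400 M⁻¹ s⁻¹)
    reagent + target ⇌ idle adduct, settled at all times (K = 2.70 M⁻¹)

Try the feed on the simulated flasks: east ended with 17.4 % of its solid substrate against the 16.8 % reckoned, and north-east held 16.1 % at 0.750 h against 16.7 %. In north-east, while solid remained, dissolved substrate was made 1.97 times faster than it was used at 0.438 h. With solid substrate at 0 % by 1.50 h, dissolved substrate still stood at 21.5 % and kept going to target, which reached 77.8 % of the charge, idle adduct counted in at 24.8 % of the charge, leaving 0.00318 M free.

The data are calculated for an exercise; scatter was added.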